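**Conventions and one assumption.** Cyclobutane locants: C1 and C4 are the quaternary carbons, C2 and C3 the CH carbons. Pyranone locants: O1', C2' (C=O), C3' (CH3), C4' (O), C5' (H), C6' (bonded to C1 or C4). "Top face" is the face of the cyclobutane that carries the C1/C4 carbon substituents that become the pyranones; "bottom face" carries the C1/C4 methyl groups and the C2/C3 carbon substituents. Assumption: the SMILES of the target describes the meso compound (pyranones cis on top; methyls and carboxyls on the bottom), so the route is not enantioselective; the carbinol centres of 7 and 8 form as a mixture that converges on oxidation.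

**Numbering used throughout.** 1 cis-2-butene-1,4-diol; 2 its acetonide; 3 2,3-dimethylmaleic anhydride; 4 photoadduct; 5 C1/C4 diol; 6 C1/C4 dialdehyde; 7 C1/C4 bis(carbinol); 8 tetraol; 9 diketone dialdehyde; 10 diketone diacid; 11 diketone anhydride; 12 bis(silyl enol ether); 13 methylmalonic acid; 14 methylmalonyl dichloride; 15 acylated intermediate; 16 bis(hydroxypyranone) anhydride; 17 bis(methoxypyranone) anhydride; 18 target.

## Analysis of the target

The target 18 is a fully substituted cyclobutane. C1 and C4 are adjacent quaternary carbons, each with a methyl group and a 4-methoxy-3-methyl-2-pyranon-6-yl ring; C2 and C3 are CH carbons, each with a carboxylic acid. Read from the SMILES, the two pyranones lie on one face and the two methyls and two carboxyls on the other. Each carboxyl is therefore cis to the methyl and trans to the pyranone on the neighbouring carbon, and the molecule is meso (a mirror plane bisects C1–C4 and C2–C3). The four stereocentres thus pose one problem of relative configuration and none of absolute configuration. The sensitive points are the 2-pyranones (vinylogous carbonates that hard nucleophiles open or demethylate), the ambident O4/O2 pair when the methyl ethers are made, and C2/C3, which can epimerise whenever they are α to an aldehyde or ester under base. The hard part is the pair of vicinal quaternary carbons that must carry two heteroaromatic rings cis to each other; attaching preformed pyranones there is not realistic. The plan rests on how each ring O1'–C2'(=O)–C3'(CH3)–C4'(O)–C5'(H)–C6' is assembled: C6', O1' and C5' are the carbonyl carbon, oxygen and methyl carbon of an acetyl group on C1 or C4, and C2'–C3'–C4' is a methylmalonyl unit. Both rings can therefore be grown last from two acetyl groups by forming C4'–C5' and O1'–C2', and the cyclobutane only has to supply a cis-1,4-diacetyl core with the C2/C3 acids masked.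

## Retrosynthetic reasoning

**18 from 17.** The two acids are uncovered last. They are kept tied as the five-membered anhydride 17, which can only span cis positions and so carries the C2/C3 relationship safely through the late steps. The forward step is a neutral hydrolysis, so nothing basic meets the methoxypyranones.

**17 from 16.** The two O4–CH3 bonds are cut. The free 4-hydroxyl is what pyranone formation delivers, so methylation belongs directly after it. The forward step must alkylate O4 rather than the ring carbonyl oxygen and must be run without any source of hydroxide, because the anhydride is present.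

**16 from 12 and 14 (key disconnection).** In each ring C4'–C5' and O1'–C2' are cut. This divides every pyranone into the three-carbon piece C2'–C3'(CH3)–C4', which is the doubly activated malonic acid 14, and the enol C5'=C6'–O1' of an acetyl group, which is the bis(silyl enol ether) 12. The alternative cut at C5'–C6' would require acylation by a carbonyl on a quaternary carbon flanked by a second quaternary carbon. The chosen cut places the C–C bond formation at the unhindered terminal CH2 of each enol ether. Two rings and four skeletal bonds are gained in one operation with no stereochemical consequence. The forward reaction passes through the doubly C-acylated species 15 and needs each arm to close on itself.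

**12 from 11, and 14 from 13.** The enol ethers come from the diketone 11 by silylation. Because both acetyl groups sit on quaternary carbons, enolisation can only go toward the methyl group. The dichloride 14 is the acid chloride of 13.

**11 from 10, 9 and 8.** The C2/C3 anhydride is the dehydration product of the cis diacid 10, which comes from the dialdehyde 9 by Pinnick oxidation. 9 is reached from the tetraol 8 in one Swern oxidation that also turns the two C1/C4 carbinols into the methyl ketones. The route goes through the dialdehyde on purpose. Any oxidant that acts stepwise on the cis-1,4-diol pair would trap the first hydroxy aldehyde as a lactol and stop at the lactone level. Only activation of all hydroxyls before any carbonyl exists avoids this.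

**8 from 7, 6, 5 and 4.** The two C(=O)–CH3 bonds are cut. Direct addition of two methyl carbanions to the anhydride 4 is not used: the ketone released by the first addition is more electrophilic than the carboxylate beside it and is attacked again, so the sequence ends at the lactone oxidation level. Instead the anhydride is reduced to the diol 5 and oxidised to the dialdehyde 6, which has no α-hydrogen. A methyl organometallic then adds to both formyl groups to give 7, and removing the ketal gives 8. This costs steps but every one is routine, and the C2/C3 ketal is inert to all of them.

**4 from 2 and 3; 2 from 1.** The cyclobutane bonds C1–C2 and C3–C4 are cut in a crossed [2+2] photocycloaddition. The anhydride ring of 3 fixes the C1/C4 carbonyls cis, the seven-membered ketal ring of 2 fixes the C2/C3 arms cis, and union with the two rings on opposite faces puts the CH2O arms on the methyl face. All four stereocentres of 18 are set in this one step and none is touched afterwards except through the C2/C3 formyl stage. The ketal 2 comes from the diol 1.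

## Alternatives that were turned down

**Alternative 1:** the cyclobutane is disconnected at C1–C2 and C3–C4, and the forward key step is the triplet-sensitised [2+2] union of 3 with 2 to the cis-anti-cis tricycle A1 (the same structure as 4).
- For: two cheap components give the whole carbocycle and all four stereocentres in one step, the two ring fusions enforce the cis pairs, and the only stereo-determining event comes first, on inexpensive material.
- Against: as a strategy it answers the easier half of the problem. A1 holds none of the heteroaromatic atoms, and the conversion of an anhydride on two quaternary carbons into two pyranones is left open.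
- Comparison: on stereocontrol it is as strong as the chosen plan, which uses this very cycloaddition as step 2. The chosen plan adds what is missing: the late double annulation that makes both rings from acetyl groups.

**Alternative 2:** the C2–CO2 and C3–CO2 bonds are cut, and the forward key step is oxidative bis-alkoxycarbonylation of the cis-3,4-dimethyl-3,4-bis(pyranonyl)cyclobutene A3 (PdCl2, CuCl2 as reoxidant, carbon monoxide, methanol) to the dimethyl ester A2.
- For: both carboxyl carbons arrive in one syn addition, so the cis relationship is mechanistic, and the face away from the two pyranones should be preferred. On this point it is stronger than the chosen route, which spends its longest stretch (reduction, two oxidations, dehydration) adjusting oxidation levels at C2/C3.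
- Against: A3 must already carry both pyranones on vicinal quaternary carbons, so a ring construction of the chosen kind is needed anyway, now on a strained cyclobutene. 2-Pyranones are dienes and conjugate acceptors that can bind divalent palladium, the cyclobutene can open electrocyclically or be chlorinated by CuCl2, and the end is the cleavage of two hindered cis methyl esters next to base-labile methoxypyranones, with a risk of epimerisation to the trans diester.
- Comparison: the chosen plan ends with water opening an anhydride, a far milder last step.

**Alternative 3:** the C2–C3 bond is cut, and the forward key step is 4π photoclosure of the cis-1,2-dimethylcyclohexa-3,5-diene-1,2-dicarboxylic anhydride A5 to the bicyclo[2.2.0]hexene A4, followed by oxidative cleavage of the cyclobutene to the C2/C3 acids.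
- For: the ring closure is intramolecular, so there is no cross-selectivity problem, and cleavage of A4 gives C2 and C3 directly at the acid level and cis. This is shorter at C2/C3 than the chosen route.
- Against: A5 is not a simple compound, since 3 is a poor dienophile and the diene must then be introduced. On direct irradiation 1,3-cyclohexadienes favour 6π opening to the triene over 4π closure. Nothing obvious directs the closure to the methyl face. A4 is a strained Dewar-type system that can revert. After cleavage a hindered anhydride sits beside two free acids that must be told apart before the acetyl groups can be made.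
- Comparison: the chosen route keeps the two pairs at different oxidation levels (anhydride against ketal) from the start, which solves that differentiation by construction.

Key step: step 12

## Route

Step 1
Reactants: 1 cis-2-butene-1,4-diol
Product: 2 2,2-dimethyl-4,7-dihydro-1,3-dioxepine
Conditions: Me2C(OMe)2, TsOH·H2O (cat.), CH2Cl2, rt; distil
Reagents that add atoms: 2,2-dimethoxypropane, COC(C)(C)OC
Why: Acid-catalysed transketalisation of a cis-1,4-diol; the Z-alkene holds the two hydroxyls in reach of one ketal carbon and removal of methanol drives the exchange.

Step 2
Reactants: 2 2,2-dimethyl-4,7-dihydro-1,3-dioxepine; 3 2,3-dimethylmaleic anhydride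
Product: 4 cis-anti-cis photoadduct: 1,4-dimethylcyclobutane-1,4-dicarboxylic anhydride (top) whose C2 and C3 carry on the bottom face the two CH2O arms of a 2,2-dimethyl-1,3-dioxepane ring
Conditions: hν (medium-pressure Hg lamp, Pyrex, λ > 300 nm), PhCOMe (sensitiser), MeCN, 2 in excess (3–5 equiv), rt
Reagents that add atoms: none
Why: Triplet-sensitised [2+2] photocycloaddition of an enone-type anhydride to a cyclic alkene through a 1,4-biradical; the five-membered anhydride and the seven-membered ketal can only be cis-fused to the new ring, which sets C1/C4 and C2/C3 as cis pairs, and closure with the two rings on opposite faces (the less crowded, anti arrangement) places the CH2O arms on the methyl face. Excess 2 should hold back the photodimerisation of 3.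

Step 3
Reactants: 4 cis-anti-cis photoadduct
Product: 5 1,4-bis(hydroxymethyl)-1,4-dimethylcyclobutane with the C2/C3 dioxepane ketal (hydroxymethyls top; methyls and ketal arms bottom)
Conditions: LiAlH4, THF, 0 °C → reflux; Fieser work-up
Reagents that add atoms: none
Why: LiAlH4 reduces a cyclic anhydride through the lactone to the 1,4-diol; the ketal is inert to hydride and no stereocentre is involved.

Step 4
Reactants: 5 C1/C4 diol
Product: 6 1,4-diformyl-1,4-dimethylcyclobutane with the C2/C3 dioxepane ketal (formyls top)
Conditions: (COCl)2, DMSO, CH2Cl2, −78 °C; Et3N, −78 → 0 °C
Reagents that add atoms: none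
Why: Swern oxidation; both hydroxyls are converted into alkoxysulfonium salts before base is added, so no hydroxy aldehyde is present to close to a lactol, and the aldehydes sit on quaternary carbons and cannot epimerise.

Step 5
Reactants: 6 C1/C4 dialdehyde
Product: 7 1,4-bis(1-hydroxyethyl)-1,4-dimethylcyclobutane with the C2/C3 dioxepane ketal (mixture at the two carbinol carbons)
Conditions: MeMgBr (5 equiv), THF, 0 °C → rt; sat. aq. NH4Cl
Reagents that add atoms: methylmagnesium bromide, C[Mg]Br
Why: Grignard addition to aldehydes; the lactolate formed after the first addition is in equilibrium with the open alkoxy aldehyde and is consumed by excess reagent, as in Grignard additions to lactols. The configuration of the new carbinol carbons is irrelevant because both are oxidised in step 7.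

Step 6
Reactants: 7 C1/C4 bis(carbinol) ketal
Product: 8 1,4-bis(1-hydroxyethyl)-2,3-bis(hydroxymethyl)-1,4-dimethylcyclobutane (hydroxyethyls top; methyls and hydroxymethyls bottom)
Conditions: TsOH·H2O (cat.), MeOH, rt; Et3N, evaporate
Reagents that add atoms: none
Why: Acid-catalysed transketalisation to methanol releases the diol from the seven-membered ketal without touching the secondary alcohols; evaporation removes the volatile ketal by-product and avoids an aqueous work-up of the polar tetraol.

Step 7
Reactants: 8 tetraol
Product: 9 1,4-diacetyl-1,4-dimethylcyclobutane-2,3-dicarbaldehyde (acetyls top; methyls and formyls bottom)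
Conditions: (COCl)2, DMSO, CH2Cl2 (8 added in CH2Cl2/DMSO), −78 °C; iPr2NEt, −78 → −30 °C; cold pH 7 buffer, used crude
Reagents that add atoms: none
Why: Fourfold Swern oxidation; all four hydroxyls are activated at −78 °C before base is added, so the cis-1,4-diol pair at C2/C3 goes to the dialdehyde and not through a lactol to a lactone, while the secondary alcohols give the methyl ketones. The hindered base, the low temperature and immediate use are meant to keep the C2/C3 formyl centres from epimerising.

Step 8
Reactants: 9 diketone dialdehyde
Product: 10 1,4-diacetyl-1,4-dimethylcyclobutane-2,3-dicarboxylic acid (acetyls top; methyls and carboxyls bottom)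
Conditions: NaClO2, NaH2PO4, 2-methyl-2-butene, t-BuOH/H2O, 0 °C → rt
Reagents that add atoms: sodium chlorite, [Na+].[O-]Cl=O
Why: Pinnick oxidation takes aldehydes to acids in a weakly acidic buffer that neither enolises the α-centres nor affects the methyl ketones; the alkene scavenges the hypochlorous acid formed.

Step 9
Reactants: 10 diketone diacid
Product: 11 1,4-diacetyl-1,4-dimethylcyclobutane-2,3-dicarboxylic anhydride (acetyls top; methyls and anhydride bottom)
Conditions: (CF3CO)2O, CH2Cl2, 0 °C → rt; evaporate
Reagents that add atoms: none
Why: Dehydration of a cis-1,2-diacid to the five-membered cyclic anhydride by way of a mixed trifluoroacetic anhydride; only the cis diacid can close, so any trans epimer from step 7 stays an acid and is left on a short silica plug.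

Step 10
Reactants: 11 diketone anhydride
Product: 12 1,4-bis[1-(trimethylsilyloxy)ethenyl]-1,4-dimethylcyclobutane-2,3-dicarboxylic anhydride (enol ethers top; methyls and anhydride bottom)
Conditions: TMSOTf (2.4 equiv), Et3N (3 equiv), CH2Cl2, 0 °C; pentane extraction, no aqueous work-up
Reagents that add atoms: trimethylsilyl trifluoromethanesulfonate, C[Si](C)(C)OS(=O)(=O)C(F)(F)F
Why: Soft enolisation and O-silylation of methyl ketones; each acetyl is on a quaternary carbon and can enolise only toward CH3, and the anhydride α-hydrogens should stay because their removal would place a double bond at the ring fusion of the bicyclo[3.2.0] system.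

Step 11
Reactants: 13 methylmalonic acid
Product: 14 methylmalonyl dichloride
Conditions: SOCl2 (neat), 45–50 °C; distil under reduced pressure
Reagents that add atoms: thionyl chloride, O=S(Cl)Cl
Why: Standard conversion of a malonic acid into its dichloride with SOCl2; distillation removes partly chlorinated material.

Step 12
Reactants: 12 bis(silyl enol ether); 14 methylmalonyl dichloride (2.3 equiv)
Product: 16 1,4-bis(4-hydroxy-3-methyl-2-oxo-2H-pyran-6-yl)-1,4-dimethylcyclobutane-2,3-dicarboxylic anhydride, via bis(acid chloride) tetraketone 15 (not isolated)
Conditions: 14, Et2O, −78 °C → rt, 16 h; collect the precipitate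
Reagents that add atoms: none
Why: Each silyl enol ether is C-acylated at its terminal CH2 carbon (the future C5') by one acid chloride group of 14, which forms C4'–C5', releases Me3SiCl and gives the doubly acylated species 15. In 15 each C6' ketone enolises toward C5' and its enol oxygen attacks the remaining acid chloride in a 6-exo-trig lactonisation that forms O1'–C2'; loss of HCl and tautomerisation of the pyran-2,4-dione give the aromatic 4-hydroxy-3-methyl-2-pyranone. The same two events on the second arm close the second ring, so four skeletal bonds and two rings are made and no stereocentre is formed or disturbed. The closest known reaction type is the base-free condensation of ketone silyl enol ethers with malonyl dichlorides to 6-substituted 4-hydroxy-2-pyranones. Regiochemistry is fixed by the substrate, since each enol ether has only its CH2 terminus to offer. The selectivity needed is closure of each acylated arm on itself rather than a second intermolecular acylation or a bridge to the neighbouring arm; the six-membered intramolecular lactonisation secures it, because a bridge through one malonyl unit would need a nine-membered ring. Excess 14 at −78 °C is meant to acylate both arms before HCl from the first lactonisation can strip the silyl group from the other enol ether. The cis-fused anhydride has no nucleophilic site, is inert to acid chlorides and HCl, and holds C2 and C3 in place.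

Step 13
Reactants: 16 bis(hydroxypyranone) anhydride
Product: 17 1,4-bis(4-methoxy-3-methyl-2-oxo-2H-pyran-6-yl)-1,4-dimethylcyclobutane-2,3-dicarboxylic anhydride (pyranones top; methyls and anhydride bottom)
Conditions: NaH (2.05 equiv), THF/DMF, 0 °C; Me2SO4 (2.5 equiv), 0 °C → rt
Reagents that add atoms: dimethyl sulfate, COS(=O)(=O)OC
Why: O-Alkylation of the metal salt of a 4-hydroxy-2-pyranone with a hard methylating agent goes mainly at O4 and gives the 4-methoxy-2-pyranone. NaH replaces the usual carbonate base because it forms no water, which would open the anhydride to carboxylates that Me2SO4 would then esterify.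

Step 14
Reactants: 17 bis(methoxypyranone) anhydride
Product: 18 1,4-bis(4-methoxy-3-methyl-2-oxo-2H-pyran-6-yl)-1,4-dimethylcyclobutane-2,3-dicarboxylic acid (pyranones top; methyls and carboxyls bottom), the target CNP0574758.1
Conditions: H2O/THF (1:1), 40 °C
Reagents that add atoms: water, O
Why: Hydrolysis of a strained cis-fused succinic-type anhydride needs neither acid nor base, so the methoxypyranones and the C2/C3 configuration are untouched and the cis diacid is released directly.

## Compound list

1 | cis-2-butene-1,4-diol | OC/C=C\CO | starting material
2 | 2,2-dimethyl-4,7-dihydro-1,3-dioxepine | CC1(C)OCC=CCO1 | intermediate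
3 | 2,3-dimethylmaleic anhydride | CC1=C(C)C(=O)OC1=O | starting material
4 | cis-anti-cis photoadduct: 1,4-dimethylcyclobutane-1,4-dicarboxylic anhydride (top) with the C2/C3 CH2O arms of a 2,2-dimethyl-1,3-dioxepane on the bottom face | O=C3OC(=O)[C@@]2(C)[C@H](CO4)[C@H](COC4(C)C)[C@]23C | intermediate
5 | 1,4-bis(hydroxymethyl)-1,4-dimethylcyclobutane with the C2/C3 dioxepane ketal | OC[C@@]1(C)[C@H](CO2)[C@H](COC2(C)C)[C@@]1(C)CO | intermediate
6 | 1,4-diformyl-1,4-dimethylcyclobutane with the C2/C3 dioxepane ketal | O=C[C@@]1(C)[C@H](CO2)[C@H](COC2(C)C)[C@@]1(C)C=O | intermediate
7 | 1,4-bis(1-hydroxyethyl)-1,4-dimethylcyclobutane with the C2/C3 dioxepane ketal (carbinol centres mixed) | CC(O)[C@@]1(C)[C@H](CO2)[C@H](COC2(C)C)[C@@]1(C)C(C)O | intermediate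
8 | 1,4-bis(1-hydroxyethyl)-2,3-bis(hydroxymethyl)-1,4-dimethylcyclobutane (carbinol centres mixed) | CC(O)[C@@]1(C)[C@H](CO)[C@H](CO)[C@@]1(C)C(C)O | intermediate
9 | 1,4-diacetyl-1,4-dimethylcyclobutane-2,3-dicarbaldehyde | CC(=O)[C@@]1(C)[C@H](C=O)[C@H](C=O)[C@@]1(C)C(C)=O | intermediate
10 | 1,4-diacetyl-1,4-dimethylcyclobutane-2,3-dicarboxylic acid | CC(=O)[C@@]1(C)[C@H](C(=O)O)[C@H](C(=O)O)[C@@]1(C)C(C)=O | intermediate
11 | 1,4-diacetyl-1,4-dimethylcyclobutane-2,3-dicarboxylic anhydride | CC(=O)[C@@]1(C)[C@H](C(=O)O2)[C@H](C2=O)[C@@]1(C)C(C)=O | intermediate
12 | 1,4-bis[1-(trimethylsilyloxy)ethenyl]-1,4-dimethylcyclobutane-2,3-dicarboxylic anhydride | C=C(O[Si](C)(C)C)[C@@]1(C)[C@H](C(=O)O4)[C@H](C4=O)[C@@]1(C)C(=C)O[Si](C)(C)C | intermediate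
13 | methylmalonic acid | CC(C(=O)O)C(=O)O | starting material
14 | methylmalonyl dichloride | CC(C(=O)Cl)C(=O)Cl | intermediate
15 | 1,4-bis(5-chloro-4-methyl-3,5-dioxopentanoyl)-1,4-dimethylcyclobutane-2,3-dicarboxylic anhydride (not isolated; chain methine centres undefined) | CC(C(=O)Cl)C(=O)CC(=O)[C@@]1(C)[C@H](C(=O)O2)[C@H](C2=O)[C@@]1(C)C(=O)CC(=O)C(C)C(=O)Cl | intermediate
16 | 1,4-bis(4-hydroxy-3-methyl-2-oxo-2H-pyran-6-yl)-1,4-dimethylcyclobutane-2,3-dicarboxylic anhydride | Cc1c(O)cc([C@@]2(C)[C@H](C(=O)O4)[C@H](C4=O)[C@@]2(C)c3cc(O)c(C)c(=O)o3)oc1=O | intermediate
17 | 1,4-bis(4-methoxy-3-methyl-2-oxo-2H-pyran-6-yl)-1,4-dimethylcyclobutane-2,3-dicarboxylic anhydride | COc1cc([C@@]2(C)[C@H](C(=O)O4)[C@H](C4=O)[C@@]2(C)c3cc(OC)c(C)c(=O)o3)oc(=O)c1C | intermediate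
18 | 1,4-bis(4-methoxy-3-methyl-2-oxo-2H-pyran-6-yl)-1,4-dimethylcyclobutane-2,3-dicarboxylic acid (CNP0574758.1) | COc1cc([C@@]2(C)[C@H](C(=O)O)[C@H](C(=O)O)[C@@]2(C)c2cc(OC)c(C)c(=O)o2)oc(=O)c1C | target

## Step count and least certain steps

Total: 14 steps. Longest linear sequence: 13 steps (steps 1–10 and 12–14); step 11 is a one-step side branch.

**Step 12 (key step).** The HCl released when the first ring closes may desilylate the second enol ether before it is acylated, which would stop the sequence at a mono-pyranone methyl ketone. One malonyl unit may also acylate enol ethers of two molecules and start oligomerisation. Fallback: set out from 12 and separate the two bond formations. C-Acylation of both enol ethers with the half-ester chloride tert-butyl 3-chloro-2-methyl-3-oxopropanoate (ZnCl2 catalysis, CH2Cl2, −20 °C → rt) releases only Me3SiCl and should give the bis(β,δ-diketo tert-butyl ester) F1. CF3CO2H/(CF3CO)2O at rt then removes the tert-butyl groups and closes both lactones, and the route is rejoined at 16.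

**Step 2.** Three processes can erode the step: photodimerisation of 3, hydrogen abstraction from the allylic O–CH2 positions of 2 by the excited anhydride, and an incomplete preference for the anti arrangement of the two rings. Fallback: set out from 3 and change the chromophore. NaBH4 reduction of one carbonyl gives 3,4-dimethylfuran-2(5H)-one F2, a butenolide whose triplet is a weaker hydrogen abstractor. Acetone-sensitised [2+2] addition of F2 to 2 should give the lactone photoadduct F3 with the same anti ring arrangement, and LiAlH4 reduction of F3 rejoins the route at 5.

**Step 7.** The cis formyl groups at C2/C3 may epimerise under the amine base, and incomplete activation of the polar tetraol may allow lactol formation. Fallback: set out from 8 and avoid free C2/C3 aldehydes under base. TEMPO/PhI(OAc)2 oxidises only the primary pair, through the lactol, to the γ-lactone diol F4. LiOH in aqueous THF opens it to the hydroxy acid F5, kept as its lithium salt so that it cannot relactonise. RuCl3 (cat.)/NaIO4 buffered with NaHCO3 then oxidises the remaining primary alcohol to the acid and both carbinols to the ketones, rejoining the route at 10 after acidification.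

**Step 10.** Once one acetyl group is enolised it may add to the neighbouring ketone in an intramolecular aldol reaction (five-membered ring). The anhydride may be silylated at its α-carbon, or the enol ethers may hydrolyse on isolation. Fallback: set out from 11 and omit the enol ether. Heating 11 with bis(2,4,6-trichlorophenyl) 2-methylmalonate (diphenyl ether, about 200 °C) is a thermal cyclocondensation of enolisable ketones with activated malonates through an acylketene; it should annulate both free methyl ketones and rejoin the route at 16. No new compound lies on this path.

**Step 13.** Methylation may go partly at the ring carbonyl oxygen (2-methoxy-4-pyranone isomers) or at C3', and adventitious hydroxide may open the anhydride and lead to methyl esters. Fallback: set out from 16 and accept ester formation. Hydrolysis (H2O/THF) gives the diacid bis(hydroxypyranone) F6. Exhaustive methylation under the classical conditions (Me2SO4, K2CO3, acetone, reflux) gives the dimethyl ester bis(methoxypyranone) F7. Me3SnOH (1,2-dichloroethane, 80 °C), a neutral reagent for methyl ester cleavage that should spare the vinylogous esters, then rejoins the route at 18.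

## Further compounds

F1 | step 12 | 1,4-bis(5-tert-butoxy-4-methyl-3,5-dioxopentanoyl)-1,4-dimethylcyclobutane-2,3-dicarboxylic anhydride | CC(C(=O)OC(C)(C)C)C(=O)CC(=O)[C@@]1(C)[C@H](C(=O)O2)[C@H](C2=O)[C@@]1(C)C(=O)CC(=O)C(C)C(=O)OC(C)(C)C
F2 | step 2 | 3,4-dimethylfuran-2(5H)-one | CC1=C(C)C(=O)OC1
F3 | step 2 | lactone photoadduct: C1 carbonyl and C4 CH2O joined as a γ-lactone on the top face, C2/C3 dioxepane ketal arms on the bottom face | O=C(O3)[C@@]1(C)[C@H](CO2)[C@H](COC2(C)C)[C@@]1(C)C3
F4 | step 7 | γ-lactone bridging C2 (carbonyl) and C3 (CH2O) of 1,4-bis(1-hydroxyethyl)-1,4-dimethylcyclobutane | CC(O)[C@@]1(C)[C@H](C(=O)O2)[C@H](C2)[C@@]1(C)C(C)O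
F5 | step 7 | 1,4-bis(1-hydroxyethyl)-3-(hydroxymethyl)-1,4-dimethylcyclobutane-2-carboxylic acid (handled as lithium salt) | CC(O)[C@@]1(C)[C@H](C(=O)O)[C@H](CO)[C@@]1(C)C(C)O
F0 | step 10 | none | none
F6 | step 13 | 1,4-bis(4-hydroxy-3-methyl-2-oxo-2H-pyran-6-yl)-1,4-dimethylcyclobutane-2,3-dicarboxylic acid | Cc1c(O)cc([C@@]2(C)[C@H](C(=O)O)[C@H](C(=O)O)[C@@]2(C)c3cc(O)c(C)c(=O)o3)oc1=O
F7 | step 13 | dimethyl 1,4-bis(4-methoxy-3-methyl-2-oxo-2H-pyran-6-yl)-1,4-dimethylcyclobutane-2,3-dicarboxylate | COc1cc([C@@]2(C)[C@H](C(=O)OC)[C@H](C(=O)OC)[C@@]2(C)c3cc(OC)c(C)c(=O)o3)oc(=O)c1C
A1 | alternative 1 | cis-anti-cis photoadduct of 3 with 2 (identical with 4) | O=C3OC(=O)[C@@]2(C)[C@H](CO4)[C@H](COC4(C)C)[C@]23C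
A2 | alternative 2 | dimethyl ester of the target | COc1cc([C@@]2(C)[C@H](C(=O)OC)[C@H](C(=O)OC)[C@@]2(C)c3cc(OC)c(C)c(=O)o3)oc(=O)c1C
A3 | alternative 2 | cis-3,4-dimethyl-3,4-bis(4-methoxy-3-methyl-2-oxo-2H-pyran-6-yl)cyclobutene | COc1cc([C@@]2(C)C=C[C@@]2(C)c2cc(OC)c(C)c(=O)o2)oc(=O)c1C
A4 | alternative 3 | 2,3-dimethylbicyclo[2.2.0]hex-5-ene-2,3-dicarboxylic anhydride (cyclobutene on the methyl face) | O=C3OC(=O)[C@@]2(C)[C@H](C=C4)[C@H]4[C@]23C
A5 | alternative 3 | cis-1,2-dimethylcyclohexa-3,5-diene-1,2-dicarboxylic anhydride | O=C1OC(=O)[C@]2(C)C=CC=C[C@]12C
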